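The zeta run stalled at 76.0% of its substrate and the gamma run at 52.6%, yet they began at similar paces, 0.758 mM min⁻¹ and 0.808 mM min⁻¹. My reading is that the enzyme keeps a steady pace while a side path, growing with the square of the substrate level, takes the missing share.

| setting | zeta | delta | gamma | Friday's | Monday's | Thursday's |
|---|---|---|---|---|---|---|
| substrate | 18 mM | 25 mM | 40 mM | 18 mM | 18 mM | 18 mM (fed, over 40.0 min) |
| enzyme | 1.8 µM | 1.8 µM | 1.8 µM | 1.8 µM | 1.8 µM | 1.8 µM |
| remark | run made earlier | run made earlier | run made earlier | one stirred flow tank at steady state, fed with the mixture as stated, mean residence time 50 min | everything together in a closed stirred flask, run for 50 min | all but substrate at the start; substrate goes in evenly over 40.0 min, the run ends at 50 min |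
| time |  |  |  |  | 50 min | 50 min |

| zeta: time / min | zeta: target / % | delta: time / min | delta: target / % | gamma: time / min | gamma: target / % |
|---|---|---|---|---|---|
| 2.50 | 10.3 | 5.00 | 17.9 | 5.00 | 9.8 |
| 4.00 | 17.7 | 8.00 | 26.4 | 8.00 | 17.2 |
| 6.00 | 26.2 | 12.0 | 37.6 | 12.0 | 24.7 |
| 8.00 | 32.6 | 15.0 | 46.1 | 15.0 | 30.3 |
| 12.0 | 50.5 | 25.0 | 62.6 | 25.0 | 45.4 |
| 20.0 | 71.8 | 40.0 | 66.1 | 40.0 | 51.4 |
| 30.0 | 76.0 | 60.0 | 68.6 | 60.0 | 52.6 |

(each reading ± 1 percentage point)

- the stated concentrations are those of everything mixed, before any reaction; amounts are the same in each set-up
- the feed brings no volume worth counting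
- the earlier runs were made in a closed, stirred flask

* the set-up with the highest amount of target at the outlet or at the end, in percent of the substrate put in ("none" if the first two lie within 2 percentage points) (Friday's / Monday's / Thursday's / none)
* amount of target at the outlet or at the end, in percent of the substrate put in, Friday's
* amount of target at the outlet or at the end, in percent of the substrate put in, Monday's
* amount of target at the outlet or at the end, in percent of the substrate put in, Thursday's

Zeta's substrate fell roughly evenly, so its mean squared level was a third of the charge squared. Lost over made equals that mean over the square of one level: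

even level = 18.5 mM

This even level is the substrate level at which the side path takes substrate as fast as 1.8 µM of enzyme does at its early full pace.

At low levels the enzyme slows. Between 12.0 min and 20.0 min, zeta made 0.479 mM min⁻¹ with about 2.67 mM left, counting target still to come as substrate. That gives a clearance of 0.179 min⁻¹, a rough pseudo-first-order constant.

In Friday's tank the enzyme works below full pace, so the side path's rate, full pace × (level / even level)², must be held against target per minute, which is clearance × level. So level = target per minute / clearance, loss over target = full pace × level / (clearance × even level²), and target = (charge − level) / (1 + loss over target). Target can't pass the charge, nor the charge minus the level, so you can bracket it: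

first round: level below 2.01 mM, target above 86.7%
put back: level near 1.74 mM, target below 90.3%

Thursday's feed, 0.450 mM min⁻¹, is slower than the early pace. Its level therefore sits near 2.51 mM, then decays to 0.418 mM, giving about 94.7%. Monday's repeats zeta, so I expect about 76.0%.

The forecast chose Monday's, with 60% for Friday's (48% to 70%), 78% for Monday's and 70% for Thursday's. Its Friday's range lies below my bracket. Its grounds: “This looks like activity lost with time or product”.

The flasks give 88.5% for Friday's, 77.1% for Monday's and 94.7% for Thursday's, so Thursday's comes first.

    substrate + enzyme → target + enzyme, rate k1*[substrate]^1.5*[enzyme]/(1 + ([substrate]/Kh1)^1.5) (2.40 mM, k = 67000 L¹·⁵ mol⁻¹·⁵ s⁻¹)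
    2 substrate → homo dimer (k = 0.0210 L mol⁻¹ s⁻¹)

The side product is homo dimer, at the end 22.6% in Monday's and 2.88% in Thursday's. Now take the neighbour: Thursday's flask with 0.0072 mM of enzyme, 4.00 times the charge. Scale the clearance with it, to 0.717 min⁻¹, and the feed level comes to 0.627 mM, far under the even level. The side path uses no enzyme, so its rate stays full pace at 1.8 µM × (level / even level)², and the enzyme here makes target at the feed rate. Held against that feed, loss over target is 0.194%, so you reckon nearly all the charge as target. The neighbour ended with target 99.6%, substrate 0.17% and homo dimer 0.255%.

(The data are simulated for substances that don't exist; scatter was added.)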